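# Proposed synthesis of (2R,4R)-hemiketal 29 (CNP0170313.2) by late-stage cyclobutenone benzannulation

## Analysis of the target

Target 29 is a pentacyclic C26 flavonoid. In flavanone numbering, a 5-methoxy-8-prenylchromanone core (rings A and C) carries a 2,2-dimethyl-2H-pyran fused linearly across C6–C7 (ring D, oxygen on C7) and a 2',6'-dioxygenated ring B on C2. C4 is not a ketone but a hemiketal carbon: O2' is bonded to C4, so C2, C3, C4, O2', C2' and C1' form ring E. Rings C and E together are a doubly benzo-fused 2,6-dioxabicyclo[3.3.1]nonane with C2 and C4 as bridgeheads and C3 as the one-atom bridge. There are two stereocentres, C2 (R) and C4 (R), but only C2 is independent: the bridge can close only on the face of ring C that carries the aryl group, and the hemiketal is reversible, so C4 is under thermodynamic control. The open 2',6'-dihydroxyflavanone is the weak point, because base can enolise C3 and expel O1 (chalcone formation), which would erase C2. Acid in turn threatens the prenyl group, the chromene double bond and the hemiketal. Ring A is hexasubstituted, so the order in which methoxy, pyran and prenyl are placed decides the regiochemistry, and ring B has both positions ortho to C1' oxygenated, which makes joining a finished ring B to C2 sterically demanding. The strategy rests on the sequence O2'–C1'–O6' of ring B: a free hydroxyl on C2', the carbon C1' bonded to C2, and an ether oxygen on C6' are the three contiguous positions that a ketene–ynol ether benzannulation lays down, and the hydroxyl it creates is the one needed for ring E.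

## Retrosynthetic reasoning

**O6'–CH2 (29 ⇒ 28).** The last bond cut is the O–C bond of a 2-(trimethylsilyl)ethyl ether on O6', leading from 29 to its mono-ether 28. The alkyne oxygen that becomes O6' must carry a carbon substituent through the annulation. This primary alkyl group has no low-temperature sigmatropic or retro-ene pathway, and fluoride removes it in one step without touching the methyl ether on O5. The forward step only releases one phenol; the cage and both stereocentres are already in place.

**Ring B and ring E (28 ⇒ 19 + 22).** Four bonds are cut at once: C4–O2' of the hemiketal, and C1'–C2', C2'–C3' and C5'–C6' of ring B. This gives alkynyl ether 19, in which C1' and C6' are the two alkyne carbons on C2 of the complete chromanone, and cyclobut-2-en-1-one 22, which supplies C2' with its oxygen, C3', C4' and C5'. The cut is made inside ring B and not at C2–C1' for these reasons: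
- A 2,6-dioxygenated aryl group is easy to buy, but it is a poor partner for bond formation at C2, since both ortho positions are blocked and such additions are hard to make enantioselective.
- A slim alkyne already attached to C2 avoids that problem.
- The two oxygens emerge differentiated (free hydroxyl on C2', ether on C6'), and the new phenol closes ring E and sets C4 in the same flask.

The forward reaction must generate a ketene from 22 under neutral conditions, add it to the ynol ether in the right orientation and in preference to the two alkenes of 19, and leave the base-sensitive C2 centre alone.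

**Cyclobutenone (22 ⇒ 21 ⇒ 20).** 22 is too reactive to store and is traced through 3-bromocyclobutan-1-one 21 (C=C bond by elimination) to 3-oxocyclobutane-1-carboxylic acid 20 (C–Br from C–CO2H). Both steps are simple and can be run shortly before use.

**C2–C1' (19 ⇒ 8 + 16).** The bond between C2 and the alkyne is cut to give the flat ring A/D chromone 8 and terminal ynol ether 16. This is where the only independent stereocentre is made, at an unhindered sp2 carbon and by catalyst control, before any bulk sits on C1'. The terminal carbon of 16 is nucleophilic both as a metal acetylide and as the β-carbon of an ynol ether, so the polarity is matched. The forward reaction must deliver 2R and tolerate an acid-sensitive alkynyl ether. Enantioselective alkynylation of chromones is established for ordinary terminal alkynes but not for alkoxyacetylenes, so this step carries real risk, is marked accordingly in the route, and has a fallback built on classical chemistry.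

**Ynol ether (16 ⇒ 13 ⇒ 9 + 10).** 16 comes from dichlorovinyl ether 13 by double dehydrochlorination and metal–halogen exchange, and 13 from 2-(trimethylsilyl)ethan-1-ol 9 and trichloroethene 10. This is the standard route to alkoxyacetylenes and needs only a primary alkoxide.

**Ring C (8 ⇒ 5 + 6).** The O1–C2 and C2–C3 bonds of the chromone are cut to give ortho-hydroxyacetophenone 5 and the one-carbon donor 6. Ring C is made last on the ring A side so that the chelated hydroxyl of 5 stays free until then.

**Ring D (5 ⇒ 3 + 4).** The pyran is cut at O7–C and C6–C to give prenylated acetophenone 3 and 3-methylbut-2-enal 4. With the prenyl group already on the carbon between the two hydroxyls, the only free ring carbon is the one between the hydroxyl and the methoxy group, so the linear fusion is the only outcome.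

**Prenyl group (3 ⇒ 1 + 2).** The C8–CH2 bond is cut to give commercial 1-(2,4-dihydroxy-6-methoxyphenyl)ethan-1-one 1 and prenyl bromide 2. The methyl ether on O5 is bought with 1, so no selective methylation of a chelated hydroxyl is ever needed. The price is a C-alkylation whose regioselectivity is not perfect.

## Alternatives that were turned down

**Alternative 1: ring A by benzannulation on O1.**
- Disconnection and key step: bonds C7–C8, C4a–C8a and C6–C7 are cut. Photolysis of diazo ketone A1 (Wolff rearrangement) gives a methoxy-substituted vinylketene, which combines with ynol ether A2, whose oxygen already carries the C2 stereocentre and a protected ring B. The product is phenol A3.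
- For it: the substitution of ring A is written by the annulation, so the prenyl group sits on C8 and O5 is distinguished from O7 without any selectivity problem. On this point it is stronger than step 1 of the chosen route. The ketene is made at room temperature, and no new catalytic reaction is needed for the stereocentre.
- Against it: A2 is the alkynyl ether of a secondary benzylic alcohol. Secondary alkyl ynol ethers undergo retro-ene fragmentation far more readily than primary ones, and the benzylic C–O bond is easily ionised, so the key partner is fragile and awkward to prepare and to C-prenylate. After A3 the route still needs side-chain deprotection and oxidation, an acid-mediated acylation to close ring C in the presence of acetal protecting groups and a prenyl group, the chromene annulation, and the final deprotection.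
- Comparison: it uses the same reaction type to build the ring that is commercially available in 1, and buys the ring that is awkward to attach. The chosen route has two steps after its key step where this one has five or more.

**Alternative 2: aryne annulation for ring C.**
- Disconnection and key step: O1–C8a and C4–C4a are cut. Fluoride converts silylaryl triflate A4 into the C4a–C8a aryne, the alkoxide of enantiopure hydroxy ester A5 adds at C8a, and the aryl anion at C4a attacks the ester to give flavanone A6.
- For it: this is the most convergent plan. The stereocentre comes from reliable asymmetric carbonyl chemistry, the electronic bias of the C5 methoxy group directs the nucleophile to C8a, and A6 is one deprotection from the target. Because ring B is symmetric about the C2–C1' axis, the two oxygens need no differentiation, so the differentiation offered by the chosen route is a convenience and not a necessity.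
- Against it: A4 is a hexasubstituted benzene with vicinal silyl and triflate groups wedged between the methoxy and prenyl substituents, and reaching it regioselectively costs many steps. The aldolate of A5 can undergo retro-aldol cleavage or dehydration under basic fluoride, and aliphatic alkoxides add to arynes less cleanly than phenoxides. The attack must also occur next to the prenyl-bearing carbon. The final acetal removal needs acid in the presence of the chromene.
- Comparison: it is stronger in convergence, but it moves the difficulty into the synthesis of A4 and keeps an uncertain key step. The chosen route reaches its ring A/D partner 8 in three steps and runs its key step under neutral conditions.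

**Alternative 3: biomimetic aromatisation of ring A.**
- Disconnection and key step: the C5–C4a bond is cut. Thermolysis of β-keto ester A7 expels the ester alcohol to give an acylketene, which acylates the nucleophilic carbon C4a of the dihydropyranone; enolisation then aromatises ring A to give flavanone A8.
- For it: the prenyl position is fixed by the chain, the stereocentre can be set early on a simple pyranone, and the key step is thermal and neutral.
- Against it: A7 is a long, polyfunctional chain with several acidic sites. O-acylation to a pyranone competes with the desired C-acylation. A8 still lacks ring D and the methyl ether: the pyran must close onto O7 and not O5, and methylation of the chelated 5-hydroxyl of a flavanone needs base, exactly the condition under which ring C opens to the chalcone and C2 is lost.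
- Comparison: it is the longest of the four plans and puts its most dangerous step after the stereocentre is set. The chosen route carries the O5 methyl ether from the first compound.

Key step: step 9

## Route

Assumption: the ring–chain equilibrium between the 2'-hydroxyflavanone and the bridged hemiketal is taken to lie on the closed side for 28 and 29; whatever its position, the route delivers the same equilibrium composition as any other source of 29.

Assumption: the antipode of the ligand StackPhos that gives the 2R configuration is selected on a model chromone, and the configuration of 19 is confirmed before the key step; both antipodes of the ligand are accessible.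

Step 1
Reactants: 1 1-(2,4-dihydroxy-6-methoxyphenyl)ethan-1-one; 2 1-bromo-3-methylbut-2-ene
Product: 3 1-[2,4-dihydroxy-6-methoxy-3-(3-methylbut-2-en-1-yl)phenyl]ethan-1-one
Conditions: 2 (1.0 equiv), 10% aq. KOH, 0 → 23 °C; chromatographic separation of isomers
Reagents that add atoms: none
Why: Nuclear prenylation of a phloroglucinol-type phenoxide: in aqueous KOH the ambident anion is alkylated on carbon, preferentially at C3' between the two hydroxyl groups, and the C5' and O-alkylated isomers are removed by chromatography. The step is accepted as modest in yield because it opens the route on an inexpensive material and fixes the prenyl position before the pyran is built.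

Step 2
Reactants: 3 1-[2,4-dihydroxy-6-methoxy-3-(3-methylbut-2-en-1-yl)phenyl]ethan-1-one; 4 3-methylbut-2-enal
Product: 5 1-[7-hydroxy-5-methoxy-2,2-dimethyl-8-(3-methylbut-2-en-1-yl)-2H-chromen-6-yl]ethan-1-one
Conditions: 4 (2 equiv), ethylenediammonium diacetate (20 mol %), xylene, 140 °C
Reagents that add atoms: none
Why: Aldol-type condensation of the phenol with the enal at C5' followed by oxa-6π electrocyclisation onto O4' (formal [3+3] chromene annulation). C5' is the only unsubstituted ring carbon and O4' the only hydroxyl next to it, so the linear pyran (ring D) is the only possible product and the chelated 2'-hydroxyl stays free for ring C.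

Step 3
Reactants: 5 1-[7-hydroxy-5-methoxy-2,2-dimethyl-8-(3-methylbut-2-en-1-yl)-2H-chromen-6-yl]ethan-1-one; 6 1,1-dimethoxy-N,N-dimethylmethanamine
Product: 8 5-methoxy-8,8-dimethyl-10-(3-methylbut-2-en-1-yl)-4H,8H-pyrano[3,2-g]chromen-4-one, via enaminone 7 (not isolated)
Conditions: 6 (2 equiv), toluene, 100 °C; concentrate; then 2 M HCl, CH2Cl2, 23 °C
Reagents that add atoms: none
Why: Condensation of the methyl ketone with the formamide acetal gives enaminone 7, and acid then triggers conjugate addition of the ortho hydroxyl and loss of dimethylamine (standard enaminone route to chromones unsubstituted at C2 and C3). Brief contact with dilute acid at room temperature is chosen so that the prenyl and chromene alkenes are not protonated.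

Step 4
Reactants: 9 2-(trimethylsilyl)ethan-1-ol; 10 trichloroethene
Product: 13 (E)-[2-(1,2-dichloroethenyloxy)ethyl]trimethylsilane, via potassium alkoxide 11 (not isolated), via dichloroethyne 12 (not isolated)
Conditions: KH (1.2 equiv), THF, 0 → 23 °C; then 10 (1.1 equiv), 23 °C
Reagents that add atoms: none
Why: Alkoxide 11 converts trichloroethene into dichloroethyne 12 by elimination and then adds to it in anti fashion, which gives the (E)-1,2-dichlorovinyl ether (standard entry to alkoxyacetylenes).

Step 5
Reactants: 13 (E)-[2-(1,2-dichloroethenyloxy)ethyl]trimethylsilane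
Product: 16 [2-(ethynyloxy)ethyl]trimethylsilane, via chloroalkynyl ether 14 (not isolated), via lithium acetylide 15 (not isolated)
Conditions: n-BuLi (2.4 equiv), Et2O, −78 → −40 °C; then H2O, −40 → 0 °C; dried toluene solution stored over K2CO3 at −20 °C
Reagents that add atoms: none
Why: Deprotonation and β-elimination give chloroalkynyl ether 14, chlorine–lithium exchange gives acetylide 15, and water protonates it on carbon (standard preparation of terminal alkoxyacetylenes). The volatile, acid-sensitive ynol ether is not purified on silica but used as a titrated solution.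

Step 6
Reactants: 8 5-methoxy-8,8-dimethyl-10-(3-methylbut-2-en-1-yl)-4H,8H-pyrano[3,2-g]chromen-4-one; 16 [2-(ethynyloxy)ethyl]trimethylsilane
Product: 19 (2R)-5-methoxy-8,8-dimethyl-10-(3-methylbut-2-en-1-yl)-2-{[2-(trimethylsilyl)ethoxy]ethynyl}-2,3-dihydro-4H,8H-pyrano[3,2-g]chromen-4-one, via benzopyrylium triflate 17 (not isolated), via silyl enol ether 18 (not isolated)
Conditions: t-BuMe2SiOTf (1.05 equiv), toluene, 23 °C; then CuI (10 mol %), StackPhos (12 mol %, antipode giving 2R), i-Pr2NEt (1.5 equiv), 16 (2 equiv), −40 °C; then NH4F, MeOH–THF, 0 °C; chromatography on Et3N-deactivated silica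
Reagents that add atoms: none
Why: Proposed new method: silylation converts 8 into benzopyrylium triflate 17, CuI and the amine convert 16 into the acetylide Cu–C≡C–OCH2CH2SiMe3 (monovalent copper acetylides of alkoxyacetylenes form under the same conditions in Sonogashira couplings), and this adds through its metal-bearing carbon, which is also the inherently nucleophilic β-carbon of an ynol ether, to C2 on the face left open by the bound P,N ligand, so that the 2R centre is set by the catalyst and enol ether 18 is then unmasked to the ketone. The closest known reaction type is the CuI/StackPhos-catalysed enantioselective conjugate alkynylation of chromones with aryl- and alkyl-substituted terminal alkynes; what has not been shown is the level and sense of induction with an alkoxyacetylide and its survival next to a silyl triflate, which is why the triflate is consumed by 8 before 16 is added. NH4F in methanol is used for the desilylation because it is neither acidic enough to hydrate the ynol ether nor basic enough to open ring C by retro-oxa-Michael reaction.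

Step 7
Reactants: 20 3-oxocyclobutane-1-carboxylic acid
Product: 21 3-bromocyclobutan-1-one
Conditions: HgO, Br2, MgSO4, CH2Cl2, 40 °C
Reagents that add atoms: bromine, BrBr
Why: Cristol–Firth variant of the Hunsdiecker reaction: radical bromodecarboxylation of the carboxylic acid gives the secondary bromide, and the ketone is inert under these conditions.

Step 8
Reactants: 21 3-bromocyclobutan-1-one
Product: 22 cyclobut-2-en-1-one
Conditions: n-Bu3N (1.1 equiv), 23 °C; vacuum transfer into a −78 °C trap; used as a cold toluene solution
Reagents that add atoms: none
Why: The bromide is β to the ketone, so the amine effects 1,2-elimination (E1cB) at room temperature. The volatile, polymerisation-prone enone is collected cold and used within hours.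

Step 9
Reactants: 19 (2R)-5-methoxy-8,8-dimethyl-10-(3-methylbut-2-en-1-yl)-2-{[2-(trimethylsilyl)ethoxy]ethynyl}-2,3-dihydro-4H,8H-pyrano[3,2-g]chromen-4-one; 22 cyclobut-2-en-1-one
Product: 28 (2R,4R)-4,2'-epoxy-5-methoxy-6'',6''-dimethyl-8-(3-methylbut-2-en-1-yl)-6'-[2-(trimethylsilyl)ethoxy]-6''H-pyrano[2'',3'':7,6]flavan-4-ol, via vinylketene 23 (not isolated), via vinylcyclobutenone 24 (not isolated), via dienylketene 25 (not isolated), via cyclohexadienone 26 (not isolated), via hydroxyflavanone 27 (not isolated)
Conditions: 22 (3 equiv, added in portions), toluene (0.2 M in 19), 80 °C, sealed vessel, exclusion of light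
Reagents that add atoms: none
Why: On heating, 22 opens by 4π electrocyclic ring opening to vinylketene 23, which is trapped by the ynol ether of 19 in a [2+2] cycloaddition in which the nucleophilic alkyne carbon C1' bonds to the ketene carbonyl carbon, giving vinylcyclobutenone 24. A second 4π opening gives dienylketene 25, 6π electrocyclisation closes ring B as cyclohexadienone 26, and tautomerisation gives phenol 27 with the free hydroxyl on C2' and the ether on C6' (bonds C1'–C2', C5'–C6' and C2'–C3'). The closest known reaction type is the thermal Danheiser benzannulation of cyclobutenones with alkoxyacetylenes to 2-substituted resorcinol monoethers. The phenol of 27 then adds to the C4 ketone by 6-exo-trig hemiketalisation (bond C4–O2', ring E), a reversible closure under thermodynamic control. The new C4 centre is controlled by C2: the one-carbon bridge C3 allows the oxygen to reach C4 only from the face of ring C that carries the aryl group, so 2R gives 4R. Regioselectivity comes from the polarisation of the ynol ether, and chemoselectivity from its much higher reactivity towards ketenes than the trisubstituted prenyl alkene and the chromene alkene. C2 is not endangered because the medium is neutral and aprotic, and the primary alkyl ynol ether has no retro-ene pathway at this temperature.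

Step 10
Reactants: 28 (2R,4R)-4,2'-epoxy-5-methoxy-6'',6''-dimethyl-8-(3-methylbut-2-en-1-yl)-6'-[2-(trimethylsilyl)ethoxy]-6''H-pyrano[2'',3'':7,6]flavan-4-ol
Product: 29 (2R,4R)-4,2'-epoxy-5-methoxy-6'',6''-dimethyl-8-(3-methylbut-2-en-1-yl)-6''H-pyrano[2'',3'':7,6]flavan-4,6'-diol
Conditions: Bu4NF (3 equiv), THF, 0 → 23 °C; then pH 7 phosphate buffer
Reagents that add atoms: none
Why: Fluoride attacks the trimethylsilyl group and the β-aryloxy substituent leaves with loss of ethene (fluoride-induced 1,2-elimination of a 2-silylethyl aryl ether). No bond to C2 or C4 is broken, and neutral aqueous work-up returns the phenol and lets the hemiketal settle in its closed form.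

## Compound list

1 | 1-(2,4-dihydroxy-6-methoxyphenyl)ethan-1-one | CC(=O)c1c(O)cc(O)cc1OC | starting material
2 | 1-bromo-3-methylbut-2-ene | CC(C)=CCBr | starting material
3 | 1-[2,4-dihydroxy-6-methoxy-3-(3-methylbut-2-en-1-yl)phenyl]ethan-1-one | CC(=O)c1c(O)c(CC=C(C)C)c(O)cc1OC | intermediate
4 | 3-methylbut-2-enal | CC(C)=CC=O | starting material
5 | 1-[7-hydroxy-5-methoxy-2,2-dimethyl-8-(3-methylbut-2-en-1-yl)-2H-chromen-6-yl]ethan-1-one | CC(=O)c1c(O)c(CC=C(C)C)c2OC(C)(C)C=Cc2c1OC | intermediate
6 | 1,1-dimethoxy-N,N-dimethylmethanamine | COC(OC)N(C)C | starting material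
7 | (E)-3-(dimethylamino)-1-[7-hydroxy-5-methoxy-2,2-dimethyl-8-(3-methylbut-2-en-1-yl)-2H-chromen-6-yl]prop-2-en-1-one | CN(C)/C=C/C(=O)c1c(O)c(CC=C(C)C)c2OC(C)(C)C=Cc2c1OC | intermediate
8 | 5-methoxy-8,8-dimethyl-10-(3-methylbut-2-en-1-yl)-4H,8H-pyrano[3,2-g]chromen-4-one | COc1c2C=CC(C)(C)Oc2c(CC=C(C)C)c2OC=CC(=O)c12 | intermediate
9 | 2-(trimethylsilyl)ethan-1-ol | C[Si](C)(C)CCO | starting material
10 | trichloroethene | ClC=C(Cl)Cl | starting material
11 | potassium 2-(trimethylsilyl)ethan-1-olate | [K+].[O-]CC[Si](C)(C)C | intermediate
12 | dichloroethyne | ClC#CCl | intermediate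
13 | (E)-[2-(1,2-dichloroethenyloxy)ethyl]trimethylsilane | Cl/C=C(/Cl)OCC[Si](C)(C)C | intermediate
14 | {2-[(chloroethynyl)oxy]ethyl}trimethylsilane | ClC#COCC[Si](C)(C)C | intermediate
15 | lithium [2-(trimethylsilyl)ethoxy]ethynide | [Li]C#COCC[Si](C)(C)C | intermediate
16 | [2-(ethynyloxy)ethyl]trimethylsilane | C#COCC[Si](C)(C)C | intermediate
17 | 4-[(tert-butyldimethylsilyl)oxy]-5-methoxy-8,8-dimethyl-10-(3-methylbut-2-en-1-yl)-8H-pyrano[3,2-g]chromen-1-ium trifluoromethanesulfonate | COc1c2C=CC(C)(C)Oc2c(CC=C(C)C)c2[O+]=CC=C(O[Si](C)(C)C(C)(C)C)c12.[O-]S(=O)(=O)C(F)(F)F | intermediate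
18 | tert-butyl{[(2R)-5-methoxy-8,8-dimethyl-10-(3-methylbut-2-en-1-yl)-2-{[2-(trimethylsilyl)ethoxy]ethynyl}-2H,8H-pyrano[3,2-g]chromen-4-yl]oxy}dimethylsilane | COc1c2C=CC(C)(C)Oc2c(CC=C(C)C)c2O[C@H](C=C(O[Si](C)(C)C(C)(C)C)c12)C#COCC[Si](C)(C)C | intermediate
19 | (2R)-5-methoxy-8,8-dimethyl-10-(3-methylbut-2-en-1-yl)-2-{[2-(trimethylsilyl)ethoxy]ethynyl}-2,3-dihydro-4H,8H-pyrano[3,2-g]chromen-4-one | COc1c2C=CC(C)(C)Oc2c(CC=C(C)C)c2O[C@H](CC(=O)c12)C#COCC[Si](C)(C)C | intermediate
20 | 3-oxocyclobutane-1-carboxylic acid | O=C1CC(C1)C(=O)O | starting material
21 | 3-bromocyclobutan-1-one | O=C1CC(Br)C1 | intermediate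
22 | cyclobut-2-en-1-one | O=C1C=CC1 | intermediate
23 | buta-1,3-dien-1-one (vinylketene) | C=CC=C=O | intermediate
24 | 2-[(2R)-chromanon-2-yl]-3-[2-(trimethylsilyl)ethoxy]-4-vinylcyclobut-2-en-1-one of the ring A/D system (mixture at the ring CH) | COc1c2C=CC(C)(C)Oc2c(CC=C(C)C)c2O[C@H](CC(=O)c12)C1=C(OCC[Si](C)(C)C)C(C=C)C1=O | intermediate
25 | dienylketene from ring opening of 24, (3E)-2-[(2R)-chromanon-2-yl]-3-[2-(trimethylsilyl)ethoxy]hexa-1,3,5-trien-1-one | COc1c2C=CC(C)(C)Oc2c(CC=C(C)C)c2O[C@H](CC(=O)c12)C(=C=O)/C(OCC[Si](C)(C)C)=C\C=C | intermediate
26 | 2-[(2R)-chromanon-2-yl]-3-[2-(trimethylsilyl)ethoxy]cyclohexa-2,4-dien-1-one | COc1c2C=CC(C)(C)Oc2c(CC=C(C)C)c2O[C@H](CC(=O)c12)C1=C(OCC[Si](C)(C)C)C=CCC1=O | intermediate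
27 | (2R)-2-{2-hydroxy-6-[2-(trimethylsilyl)ethoxy]phenyl}-5-methoxy-8,8-dimethyl-10-(3-methylbut-2-en-1-yl)-2,3-dihydro-4H,8H-pyrano[3,2-g]chromen-4-one | COc1c2C=CC(C)(C)Oc2c(CC=C(C)C)c2O[C@H](CC(=O)c12)c1c(O)cccc1OCC[Si](C)(C)C | intermediate
28 | (2R,4R)-4,2'-epoxy-5-methoxy-6'',6''-dimethyl-8-(3-methylbut-2-en-1-yl)-6'-[2-(trimethylsilyl)ethoxy]-6''H-pyrano[2'',3'':7,6]flavan-4-ol | COc1c2c(c(CC=C(C)C)c3c1[C@@]1(O)C[C@@H](O3)c3c(OCC[Si](C)(C)C)cccc3O1)OC(C)(C)C=C2 | intermediate
29 | (2R,4R)-4,2'-epoxy-5-methoxy-6'',6''-dimethyl-8-(3-methylbut-2-en-1-yl)-6''H-pyrano[2'',3'':7,6]flavan-4,6'-diol | COc1c2c(c(CC=C(C)C)c3c1[C@@]1(O)C[C@@H](O3)c3c(O)cccc3O1)OC(C)(C)C=C2 | target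

## Step count and least certain steps

Total step count: 10. Longest linear sequence: 6 steps (steps 1, 2, 3, 6, 9 and 10, from 1). The ynol ether (steps 4 and 5) and cyclobutenone (steps 7 and 8) branches are two steps each.

**Step 6 (proposed new method).**
- What may go wrong: the electron-rich alkyne may attack the pyrylium ion without copper, giving a racemic background reaction. The ynol ether may be consumed by electrophilic silylation or oligomerisation. The donor-stabilised pyrylium ion may add the acetylide sluggishly, and the induction with an alkoxyacetylide is unknown. The doubly activated propargylic C2–O1 bond of 19 may also ionise on acidic supports, eroding the enantiomeric purity.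
- Fallback, classical chemistry only, from 5 to 29; it gives up the benzannulation and catalytic control. Claisen–Schmidt condensation of 5 with 2,6-bis(methoxymethoxy)benzaldehyde F1 (KOH, EtOH; F1 by methoxymethylation of commercial 2,6-dihydroxybenzaldehyde) gives the 2'-hydroxychalcone F2. Oxa-Michael ring closure (NaOAc, EtOH, reflux) gives the racemic flavanone F3. Preparative chromatography on a chiral stationary phase gives the (2R)-flavanone F4, the same structure as A6; the unwanted enantiomer can be recycled through the chalcone with base. Acetal cleavage (2 M HCl, THF, 45 °C, no alcohol, to avoid a mixed ketal at C4) releases both phenols, one of which closes ring E, giving 29.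

**Step 9 (key step).**
- What may go wrong: the vinylketene and cyclobutenone may oligomerise before the ynol ether captures the ketene. The ynol ether may fragment thermally if higher temperature is needed. Excess ketene may acylate the new phenol or the hemiketal hydroxyl; such esters would be cleaved in step 10. Ring E may close incompletely at the ether stage.
- Fallback, from 19, rejoining at 24: generate the same vinylketene at room temperature by photochemical Wolff rearrangement of 1-diazobut-3-en-2-one F5 (from but-3-en-2-one by detrifluoroacetylative diazo transfer; 450 nm light-emitting diodes, CH2Cl2, 23 °C, a wavelength at which the chromanone and chromene of 19 do not absorb). The [2+2] adduct 24 then forms without heating while the ynol ether is consumed, and 24 is warmed in toluene to complete the sequence to 28.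

**Step 10.**
- What may go wrong: under basic fluoride the hemiketal can open to the keto-phenoxide. Enolisation at C3 and expulsion of O1 (retro-oxa-Michael reaction to the chalcone) followed by re-closure would erode the configuration at C2, and with it C4.
- Fallback, from 28 to 29, with a different mode of cleavage: electrophilic activation of the ether oxygen with BF3·OEt2 (CH2Cl2, −20 → 0 °C) induces β-silyl fragmentation with loss of ethene in a non-basic medium, in which no enolate can form. Aqueous work-up returns the hemiketal. No new compound is involved.

**Step 1.**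
- What may go wrong: poor selectivity between C3' and C5', competing O-alkylation and double alkylation, and hence low recovery of 3.
- Fallback, from 1 to 3: selective etherification of the non-chelated 4'-hydroxyl with 3-chloro-3-methylbut-1-yne (K2CO3, KI, CuI cat., acetone, 60 °C) gives 1-{2-hydroxy-6-methoxy-4-[(2-methylbut-3-yn-2-yl)oxy]phenyl}ethan-1-one F6. Semihydrogenation (H2, Pd/CaCO3 poisoned with Pb(OAc)2, quinoline, EtOAc) gives 1-{2-hydroxy-6-methoxy-4-[(2-methylbut-3-en-2-yl)oxy]phenyl}ethan-1-one F7. Aromatic Claisen rearrangement (N,N-diethylaniline, 130 °C) delivers the 3-methylbut-2-enyl group to an ortho carbon. C3' is expected to be preferred because the chelated ortho-hydroxy ketone gives the C3'–C4' bond more double-bond character, and this gives 3.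

## Further compounds

F1 | step 6 | 2,6-bis(methoxymethoxy)benzaldehyde | O=Cc1c(OCOC)cccc1OCOC
F2 | step 6 | (E)-3-[2,6-bis(methoxymethoxy)phenyl]-1-[7-hydroxy-5-methoxy-2,2-dimethyl-8-(3-methylbut-2-en-1-yl)-2H-chromen-6-yl]prop-2-en-1-one | COCOc1cccc(OCOC)c1/C=C/C(=O)c1c(O)c(CC=C(C)C)c2OC(C)(C)C=Cc2c1OC
F3 | step 6 | rac-2-[2,6-bis(methoxymethoxy)phenyl]-5-methoxy-8,8-dimethyl-10-(3-methylbut-2-en-1-yl)-2,3-dihydro-4H,8H-pyrano[3,2-g]chromen-4-one | COc1c2C=CC(C)(C)Oc2c(CC=C(C)C)c2OC(CC(=O)c12)c1c(OCOC)cccc1OCOC
F4 | step 6 | (2R)-2-[2,6-bis(methoxymethoxy)phenyl]-5-methoxy-8,8-dimethyl-10-(3-methylbut-2-en-1-yl)-2,3-dihydro-4H,8H-pyrano[3,2-g]chromen-4-one | COc1c2C=CC(C)(C)Oc2c(CC=C(C)C)c2O[C@H](CC(=O)c12)c1c(OCOC)cccc1OCOC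
F5 | step 9 | 1-diazobut-3-en-2-one | C=CC(=O)C=[N+]=[N-]
F0 | step 10 | none | none
F6 | step 1 | 1-{2-hydroxy-6-methoxy-4-[(2-methylbut-3-yn-2-yl)oxy]phenyl}ethan-1-one | CC(=O)c1c(O)cc(OC(C)(C)C#C)cc1OC
F7 | step 1 | 1-{2-hydroxy-6-methoxy-4-[(2-methylbut-3-en-2-yl)oxy]phenyl}ethan-1-one | CC(=O)c1c(O)cc(OC(C)(C)C=C)cc1OC
A1 | alternative 1 | 1-diazo-3-methoxybut-3-en-2-one | C=C(OC)C(=O)C=[N+]=[N-]
A2 | alternative 1 | tert-butyl{(3R)-3-[2,6-bis(methoxymethoxy)phenyl]-3-[(5-methylhex-4-en-1-yn-1-yl)oxy]propoxy}dimethylsilane | CC(C)=CCC#CO[C@H](CCO[Si](C)(C)C(C)(C)C)c1c(OCOC)cccc1OCOC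
A3 | alternative 1 | 3-{(1R)-1-[2,6-bis(methoxymethoxy)phenyl]-3-[(tert-butyldimethylsilyl)oxy]propoxy}-5-methoxy-2-(3-methylbut-2-en-1-yl)phenol | COc1cc(O)c(CC=C(C)C)c(O[C@H](CCO[Si](C)(C)C(C)(C)C)c2c(OCOC)cccc2OCOC)c1
A4 | alternative 2 | 5-methoxy-2,2-dimethyl-8-(3-methylbut-2-en-1-yl)-6-(trimethylsilyl)-2H-chromen-7-yl trifluoromethanesulfonate | COc1c2C=CC(C)(C)Oc2c(CC=C(C)C)c(OS(=O)(=O)C(F)(F)F)c1[Si](C)(C)C
A5 | alternative 2 | methyl (3R)-3-[2,6-bis(methoxymethoxy)phenyl]-3-hydroxypropanoate | O[C@H](CC(=O)OC)c1c(OCOC)cccc1OCOC
A6 | alternative 2 | (2R)-2-[2,6-bis(methoxymethoxy)phenyl]-5-methoxy-8,8-dimethyl-10-(3-methylbut-2-en-1-yl)-2,3-dihydro-4H,8H-pyrano[3,2-g]chromen-4-one | COc1c2C=CC(C)(C)Oc2c(CC=C(C)C)c2O[C@H](CC(=O)c12)c1c(OCOC)cccc1OCOC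
A7 | alternative 3 | tert-butyl 4-{(2R)-2-[2,6-bis(methoxymethoxy)phenyl]-4-oxo-3,4-dihydro-2H-pyran-6-yl}-7-methyl-3-oxooct-6-enoate | CC(C)=CCC(C(=O)CC(=O)OC(C)(C)C)C1=CC(=O)C[C@@H](O1)c1c(OCOC)cccc1OCOC
A8 | alternative 3 | (2R)-2-[2,6-bis(methoxymethoxy)phenyl]-5,7-dihydroxy-8-(3-methylbut-2-en-1-yl)-2,3-dihydro-4H-chromen-4-one | Oc1cc(O)c(CC=C(C)C)c2O[C@H](CC(=O)c12)c1c(OCOC)cccc1OCOC
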